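**Retrosynthetic overview** (target numbered as 3-[(2S)-2-acetoxypropyl]-2-hydroxy-5,6,8-trimethoxy-1,4-naphthoquinone; ring A = arene, ring B = quinone)
- Last disconnections: the side-chain acetate, then the C2–OH. The C2 oxygen and the side-chain carbinol carbon are 1,4-related (C2, C3, CH2, CH), so one oxygen can tie them into a dihydrofuran (ring C, not in the target), which hydroxide later opens at C2.
- Ring B is cut at C1–C2 and C4–C4a, giving N,N-diethyl-2,4,5-trimethoxybenzamide and methyl (5S)-5-methyl-4,5-dihydrofuran-3-carboxylate, joined in a one-pot anionic [3+3] annulation.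
- Enabling features: in ring A, the C4a–H lies between C8a (carrying C1 as a carboxamide) and the C5 methoxy, so both direct lithium there. In ring C, the future C2–H is α to the ring oxygen and β to the C4 carbonyl, so it can be lithiated under chelation, and the product arrives at the quinone oxidation level.
- The dihydrofuran ester comes from (S)-γ-valerolactone by formylation and acyl-lactone rearrangement.
- Ring order: ring A is bought, ring C is made first, ring B is closed in the key step, ring C is opened afterwards.

Key step: step 4

Remark on the chemistry: the target stereocenter is S; it is bought as the carbinol carbon of (S)-γ-valerolactone, and no step breaks its C–O bond or makes its hydrogen acidic.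

**Step 1**
Reactants: 1 (S)-γ-valerolactone [(5S)-5-methyldihydrofuran-2(3H)-one]
Product: 2 (5S)-3-(hydroxymethylene)-5-methyldihydrofuran-2(3H)-one (enol form of the α-formyl lactone)
Conditions: NaH, HCO2Et, EtOH (cat.), Et2O, 0 °C to rt; cold dilute HCl work-up
Reagents that add atoms: ethyl formate, CCOC=O
Why: Crossed Claisen condensation of the lactone enolate with a non-enolizable formate, driven by irreversible formation of the stabilized sodium enolate of 2; C5 is neither acidic nor attacked, so its S configuration is carried through.

**Step 2**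
Reactants: 2 (5S)-3-(hydroxymethylene)-5-methyldihydrofuran-2(3H)-one
Product: 4 methyl (5S)-5-methyl-4,5-dihydrofuran-3-carboxylate, via acetal ester 3 (not isolated)
Conditions: dry HCl (1 M) in MeOH, 0 °C to rt; concentrate; then TsOH (cat.), toluene, 110 °C, MeOH distilled off
Reagents that add atoms: methanol, CO
Why: Acid-catalysed acyl-lactone rearrangement, in which methanolysis opens the lactone at the acyl–oxygen bond, the freed C5 hydroxyl closes onto the formyl carbon as a cyclic methyl acetal (3, all diastereomers converge) and acid-catalysed β-elimination of methanol should give the conjugated vinylogous carbonate 4; the C5–O bond is never cleaved, so S is retained.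

**Step 3**
Reactants: 5 2,4,5-trimethoxybenzoic acid
Product: 7 N,N-diethyl-2,4,5-trimethoxybenzamide, via acid chloride 6 (not isolated)
Conditions: (COCl)2, DMF (cat.), CH2Cl2, 0 °C to rt; then Et2NH, Et3N, CH2Cl2, 0 °C to rt
Reagents that add atoms: diethylamine, CCNCC
Why: Acid chloride formation by Vilsmeier-type activation followed by Schotten–Baumann-type amidation should install the diethylcarboxamide that serves first as metalation director and then as acyl donor.

**Step 4**
Reactants: 7 N,N-diethyl-2,4,5-trimethoxybenzamide; 4 methyl (5S)-5-methyl-4,5-dihydrofuran-3-carboxylate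
Product: 12 (2S)-5,6,8-trimethoxy-2-methyl-2,3-dihydronaphtho[2,3-b]furan-4,9-dione, via aryllithium 8 (not isolated), via keto amide 9 (not isolated), via vinyllithium 10 (not isolated), via hemiaminal alkoxide 11 (not isolated)
Conditions: s-BuLi, TMEDA, THF, −78 °C; then 4, −78 to −40 °C; then LiTMP (lithium 2,2,6,6-tetramethylpiperidide, pre-formed solution), −78 to −20 °C; inverse quench into cold 1 M HCl
Reagents that add atoms: none
Why: Proposed new method: a one-pot anionic [3+3] annulation is proposed in which the carboxamide and the flanking 5-methoxy group together direct s-BuLi to the arene carbon between them (8), this hard, hindered aryllithium adds 1,2 to the ester carbonyl of 4 and the adduct collapses to keto amide 9 (the C4–C4a bond), LiTMP then removes the dihydrofuran C2–H, which is α to the ring oxygen and β to the new ketone so that lithium is held in a five-membered chelate (10), and the vinyl carbanion adds to the twisted diethylamide to give 11 (the C1–C2 bond), which releases diethylamine and the quinone only on acidic quench. The closest known reaction types are the tandem directed-ortho-metalation synthesis of anthraquinones from ortho-lithiated N,N-diethylbenzamides and aryl aldehydes and the β-lithiation of β-alkoxyacrylates to chelated vinyllithiums that add to carbonyl compounds; new here is the pairing of an ester as first electrophile with a non-aromatic vinyl C–H as second metalation site, which is why the quinone oxidation level should be reached without an oxidant. Ring B closes by 6-exo-trig attack of the vinyllithium on the amide carbonyl, and ring C is carried through untouched. No stereocenter is created in 12 (the hemiaminal carbon of 11 is lost on quench) and the S carbinol carbon is neither acidic nor attacked. The step needs site selectivity in both metalations and carbonyl addition instead of conjugate addition or proton transfer in the acylation: the amide outranks methoxy as director so the C–H between the two methoxy groups is left alone, C2–H is the only activated hydrogen of 9 and LiTMP can neither add to nor reduce the ketone, and a hard aryllithium at −78 °C is expected to prefer the ester carbonyl.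

**Step 5**
Reactants: 12 (2S)-5,6,8-trimethoxy-2-methyl-2,3-dihydronaphtho[2,3-b]furan-4,9-dione
Product: 13 2-hydroxy-3-[(2S)-2-hydroxypropyl]-5,6,8-trimethoxynaphthalene-1,4-dione
Conditions: NaOH (0.5 M aq), THF, degassed, rt to 40 °C; then cold 1 M HCl to pH 3
Reagents that add atoms: sodium hydroxide, [Na+].[OH-]
Why: Addition–elimination of hydroxide at the vinylogous ester carbon C9a, the known alkaline ring opening of furano- and pyrano-fused 1,4-naphthoquinones, is driven by formation of the resonance-stabilized 2-oxidoquinone anion and breaks only the sp2 C–O bond, so the carbinol center keeps its S configuration.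

**Step 6**
Reactants: 13 2-hydroxy-3-[(2S)-2-hydroxypropyl]-5,6,8-trimethoxynaphthalene-1,4-dione
Product: 15 (2S)-1-(3-hydroxy-5,7,8-trimethoxy-1,4-dioxo-1,4-dihydronaphthalen-2-yl)propan-2-yl acetate (the target), via diacetate 14 (not isolated)
Conditions: Ac2O, pyridine, DMAP (cat.), CH2Cl2, 0 °C to rt; then MeOH, rt
Reagents that add atoms: acetic anhydride, CC(=O)OC(C)=O
Why: Exhaustive DMAP-catalysed acetylation followed by chemoselective acyl transfer from the quinonyl acetate of 14 to methanol should work because that acetate is a vinylogous mixed anhydride with a leaving group of carboxylic-acid acidity, whereas the secondary alkyl acetate is inert under these conditions.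

**Compound list**
1 | (S)-γ-valerolactone, (5S)-5-methyldihydrofuran-2(3H)-one | C[C@H]1CCC(=O)O1 | starting material
2 | (5S)-3-(hydroxymethylene)-5-methyldihydrofuran-2(3H)-one (alkene geometry not defined) | C[C@H]1CC(=CO)C(=O)O1 | intermediate
3 | methyl (5S)-2-methoxy-5-methyltetrahydrofuran-3-carboxylate (mixture at C2 and C3) | C[C@H]1CC(C(=O)OC)C(OC)O1 | intermediate
4 | methyl (5S)-5-methyl-4,5-dihydrofuran-3-carboxylate | C[C@H]1CC(C(=O)OC)=CO1 | intermediate
5 | 2,4,5-trimethoxybenzoic acid | COc1cc(OC)c(C(=O)O)cc1OC | starting material
6 | 2,4,5-trimethoxybenzoyl chloride | COc1cc(OC)c(C(Cl)=O)cc1OC | intermediate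
7 | N,N-diethyl-2,4,5-trimethoxybenzamide | CCN(CC)C(=O)c1cc(OC)c(OC)cc1OC | intermediate
8 | N,N-diethyl-2-lithio-3,4,6-trimethoxybenzamide | CCN(CC)C(=O)c1c([Li])c(OC)c(OC)cc1OC | intermediate
9 | N,N-diethyl-3,4,6-trimethoxy-2-[(5S)-5-methyl-4,5-dihydrofuran-3-carbonyl]benzamide | C[C@H]1CC(C(=O)c2c(OC)c(OC)cc(OC)c2C(=O)N(CC)CC)=CO1 | intermediate
10 | N,N-diethyl-2-[(5S)-2-lithio-5-methyl-4,5-dihydrofuran-3-carbonyl]-3,4,6-trimethoxybenzamide | C[C@H]1CC(C(=O)c2c(OC)c(OC)cc(OC)c2C(=O)N(CC)CC)=C([Li])O1 | intermediate
11 | lithium (2S)-9-(diethylamino)-5,6,8-trimethoxy-2-methyl-4-oxo-2,3,4,9-tetrahydronaphtho[2,3-b]furan-9-olate (both C9 epimers) | C[C@H]1CC2=C(O1)C(O[Li])(N(CC)CC)c1c(OC)cc(OC)c(OC)c1C2=O | intermediate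
12 | (2S)-5,6,8-trimethoxy-2-methyl-2,3-dihydronaphtho[2,3-b]furan-4,9-dione | C[C@H]1CC2=C(O1)C(=O)c1c(OC)cc(OC)c(OC)c1C2=O | intermediate
13 | 2-hydroxy-3-[(2S)-2-hydroxypropyl]-5,6,8-trimethoxynaphthalene-1,4-dione | COc1cc(OC)c2c(c1OC)C(=O)C(C[C@H](C)O)=C(O)C2=O | intermediate
14 | (2S)-1-(3-acetoxy-5,7,8-trimethoxy-1,4-dioxo-1,4-dihydronaphthalen-2-yl)propan-2-yl acetate | COc1cc(OC)c2c(c1OC)C(=O)C(C[C@H](C)OC(C)=O)=C(OC(C)=O)C2=O | intermediate
15 | (2S)-1-(3-hydroxy-5,7,8-trimethoxy-1,4-dioxo-1,4-dihydronaphthalen-2-yl)propan-2-yl acetate | COc1cc(OC)c2c(c1OC)C(=O)C(C[C@H](C)OC(C)=O)=C(O)C2=O | target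

**Step count and risks**
Total steps: 6. Longest linear sequence: 5 steps (steps 1, 2, 4, 5, 6 from (S)-γ-valerolactone).

Steps most likely to fail:

1. Step 4. What may go wrong: conjugate addition of the aryllithium to the vinylogous carbonate with opening of ring C, proton transfer from C2–H of 4 to the aryllithium, over-addition to the ketone of 9, or incomplete second metalation. The fallback uses known chemistry and makes the two ring bonds one at a time in the reverse order; it sets out from ester 4 and acid chloride 6 and comes back at 12. Ester 4 is lithiated at C2 with LiN(iPr)2 in THF at −90 °C (the established β-lithiation of β-alkoxyacrylates) to give methyl (5S)-2-lithio-5-methyl-4,5-dihydrofuran-3-carboxylate F1, which is added to a solution of 6 at −90 °C to give methyl (5S)-5-methyl-2-(2,4,5-trimethoxybenzoyl)-4,5-dihydrofuran-3-carboxylate F2. Saponification (LiOH, THF/H2O) should give (5S)-5-methyl-2-(2,4,5-trimethoxybenzoyl)-4,5-dihydrofuran-3-carboxylic acid F3. Intramolecular Friedel–Crafts acylation (P2O5 in MeSO3H, rt) at the only free ortho carbon of the aryl ketone, in the manner of the cyclization of 2-aroylbenzoic acids to anthraquinones, should then close ring B to 12.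

2. Step 5. What may go wrong: attack of hydroxide at the ring methoxy carbons, oxidative degradation of the electron-rich oxidoquinone if air enters, or re-closure of ring C during acidification. The fallback replaces hydroxide by an amine and acetylates before the enol is unveiled; it sets out from 12 and comes back at 15. Pyrrolidine in EtOH at rt should open ring C by addition–elimination to 3-[(2S)-2-hydroxypropyl]-5,6,8-trimethoxy-2-(pyrrolidin-1-yl)naphthalene-1,4-dione F4. Acetylation (Ac2O, pyridine, DMAP) gives (2S)-1-[5,7,8-trimethoxy-1,4-dioxo-3-(pyrrolidin-1-yl)-1,4-dihydronaphthalen-2-yl]propan-2-yl acetate F5. Mild acid hydrolysis of the vinylogous amide (2 M HCl, THF, 40 °C) should then give 15 directly, with no selective deacetylation needed.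

3. Step 2. What may go wrong: incomplete loss of methanol from the acetal, or acid-induced oligomerization of the electron-rich dihydrofuran during the elimination. The fallback builds the ester onto a preformed enol ether; it sets out from 1 and comes back at 4. Reduction of 1 (iBu2AlH, CH2Cl2, −78 °C) gives (5S)-5-methyltetrahydrofuran-2-ol F6. Mesylation (MsCl, Et3N, CH2Cl2, 0 °C) gives (5S)-5-methyltetrahydrofuran-2-yl methanesulfonate F7, which eliminates on warming to (2S)-2-methyl-2,3-dihydrofuran F8. C-Acylation of the enol ether with Cl3CCOCl and pyridine gives 2,2,2-trichloro-1-[(5S)-5-methyl-4,5-dihydrofuran-3-yl]ethan-1-one F9, and haloform-type cleavage (MeOH, K2CO3, rt) should give 4.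

**Further compounds**
F1 | step 4 | methyl (5S)-2-lithio-5-methyl-4,5-dihydrofuran-3-carboxylate | C[C@H]1CC(C(=O)OC)=C([Li])O1
F2 | step 4 | methyl (5S)-5-methyl-2-(2,4,5-trimethoxybenzoyl)-4,5-dihydrofuran-3-carboxylate | C[C@H]1CC(C(=O)OC)=C(O1)C(=O)c1cc(OC)c(OC)cc1OC
F3 | step 4 | (5S)-5-methyl-2-(2,4,5-trimethoxybenzoyl)-4,5-dihydrofuran-3-carboxylic acid | C[C@H]1CC(C(=O)O)=C(O1)C(=O)c1cc(OC)c(OC)cc1OC
F4 | step 5 | 3-[(2S)-2-hydroxypropyl]-5,6,8-trimethoxy-2-(pyrrolidin-1-yl)naphthalene-1,4-dione | COc1cc(OC)c2c(c1OC)C(=O)C(C[C@H](C)O)=C(N1CCCC1)C2=O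
F5 | step 5 | (2S)-1-[5,7,8-trimethoxy-1,4-dioxo-3-(pyrrolidin-1-yl)-1,4-dihydronaphthalen-2-yl]propan-2-yl acetate | COc1cc(OC)c2c(c1OC)C(=O)C(C[C@H](C)OC(C)=O)=C(N1CCCC1)C2=O
F6 | step 2 | (5S)-5-methyltetrahydrofuran-2-ol (both anomers) | C[C@H]1CCC(O)O1
F7 | step 2 | (5S)-5-methyltetrahydrofuran-2-yl methanesulfonate | C[C@H]1CCC(OS(C)(=O)=O)O1
F8 | step 2 | (2S)-2-methyl-2,3-dihydrofuran | C[C@H]1CC=CO1
F9 | step 2 | 2,2,2-trichloro-1-[(5S)-5-methyl-4,5-dihydrofuran-3-yl]ethan-1-one | C[C@H]1CC(C(=O)C(Cl)(Cl)Cl)=CO1
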